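**Strategy.** Everything rests on cutting C5–C10 and C3–C4 of the cis-decalin at once. Ring A carries four contiguous stereocentres (C3 carbinol, methyl-bearing C4 and quaternary C5, ring-fusion C10). They map onto the cyclohexene formed from a 1-oxygenated (E,E)-diene (C10=C1–C2=C3) and an (E)-2-methylbut-2-enoyl alkene (C4=C5). Both partners sit on one chain, linked by C6(=O)–C7–C8–C9, so one intramolecular Diels–Alder reaction closes rings A and B and sets all four centres. The precursor is an open-chain undecatrienone: PMB dienol ether at one end, tigloyl ketone at the other, and a single chiral-pool silyloxy centre at C8 that steers the facial course. C8 later becomes the ketone; the C7=C11 geometry is locked through a furan.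

Key step: step 9

Remark on the chemistry: bicyclic compounds carry eremophilane numbering. β is the face of the C4 and C5 methyl groups and α the opposite face. Centres left open in the SMILES of 24 and 26 are transient mixtures that are erased later.

Step 1
Reactants: 1 ethyl (S)-4-chloro-3-hydroxybutanoate
Product: 2 ethyl 2-[(2S)-oxiran-2-yl]acetate
Conditions: Ag2O, 1,2-dimethoxyethane, reflux, dark
Reagents that add atoms: none
Why: Silver-assisted intramolecular Williamson etherification closes the epoxide without free base, so E1cB drift of the β,γ-epoxy ester to a 4-hydroxycrotonate is avoided and the carbinol C–O bond (future C8) is never broken.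

Step 2
Reactants: 2 ethyl 2-[(2S)-oxiran-2-yl]acetate; 3 vinylmagnesium bromide
Product: 4 ethyl (R)-3-hydroxyhex-5-enoate
Conditions: 3 (2 equiv), CuI (20 mol %), THF, −40 °C
Reagents that add atoms: none
Why: Copper-catalysed SN2 opening of a terminal epoxide by a vinyl Grignard reagent occurs at the CH2 terminus faster than attack on the ester at low temperature, so the stereocentre is retained (S becomes R only through CIP priorities).

Step 3
Reactants: 4 ethyl (R)-3-hydroxyhex-5-enoate
Product: 5 (3R)-3-hydroxy-N-methoxy-N-methylhex-5-enamide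
Conditions: MeNH(OMe)·HCl, i-PrMgCl, THF, −20 → 0 °C
Reagents that add atoms: N,O-dimethylhydroxylamine hydrochloride, CNOC.Cl
Why: Weinreb amide synthesis by aminolysis with the chloromagnesium amide made in situ, one extra Grignard equivalent holding the free hydroxyl as its alkoxide so that no dehydration occurs.

Step 4
Reactants: 5 (3R)-3-hydroxy-N-methoxy-N-methylhex-5-enamide
Product: 6 (3R)-3-(tert-butyldimethylsilyloxy)-N-methoxy-N-methylhex-5-enamide
Conditions: TBSCl, imidazole, DMF, rt
Reagents that add atoms: tert-butyldimethylsilyl chloride, CC(C)(C)[Si](C)(C)Cl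
Why: Standard imidazole-promoted silylation installs the bulky ether that serves as the equatorial anchor in step 9 and blocks retro-aldol pathways.

Step 5
Reactants: 6 (3R)-3-(tert-butyldimethylsilyloxy)-N-methoxy-N-methylhex-5-enamide; 7 (E)-crotonaldehyde
Product: 8 (3R,5E)-3-(tert-butyldimethylsilyloxy)-N-methoxy-N-methyl-7-oxohept-5-enamide
Conditions: 7 (5 equiv), second-generation Hoveyda–Grubbs catalyst RuCl2(H2IMes)(=CH-C6H4-2-O-i-Pr) (3 mol %), CH2Cl2, 40 °C
Reagents that add atoms: none
Why: Olefin cross-metathesis of an unhindered terminal alkene with an electron-poor enal is selective for the cross product and gives the (E)-enal under thermodynamic control, which fixes the C10=C1 geometry.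

Step 6
Reactants: 8 (3R,5E)-3-(tert-butyldimethylsilyloxy)-N-methoxy-N-methyl-7-oxohept-5-enamide
Product: 9 (3R,5E,7E)-3-(tert-butyldimethylsilyloxy)-8-iodo-N-methoxy-N-methylocta-5,7-dienamide
Conditions: CHI3, CrCl2, THF–dioxane, 0 °C → rt
Reagents that add atoms: iodoform, C(I)(I)I
Why: Takai olefination through a geminal dichromium carbenoid turns aldehydes into (E)-vinyl iodides and tolerates amide and silyl ether, so C3 is added with the C2=C3 geometry set by the reagent rather than by γ-deprotonation of an enal, which would favour the unreactive (Z)-C10=C1 dienol ether.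

Step 7
Reactants: 9 (3R,5E,7E)-3-(tert-butyldimethylsilyloxy)-8-iodo-N-methoxy-N-methylocta-5,7-dienamide; 10 4-methoxybenzyl alcohol
Product: 11 (3R,5E,7E)-3-(tert-butyldimethylsilyloxy)-N-methoxy-8-(4-methoxybenzyloxy)-N-methylocta-5,7-dienamide
Conditions: 10 (2 equiv), CuI (10 mol %), 3,4,7,8-tetramethyl-1,10-phenanthroline (20 mol %), Cs2CO3, PhMe, 80 °C
Reagents that add atoms: none
Why: Ullmann-type copper-catalysed C–O coupling of alkenyl iodides with primary alcohols retains alkene geometry and so gives the (E,E)-1-alkoxydiene stereospecifically, the amide α-protons are too weakly acidic for carbonate to expel the β-silyloxy group, and PMB is orthogonal to every silyl ether used later.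

Step 8
Reactants: 11 (3R,5E,7E)-3-(tert-butyldimethylsilyloxy)-N-methoxy-8-(4-methoxybenzyloxy)-N-methylocta-5,7-dienamide; 12 (E)-2-bromobut-2-ene
Product: 14 (2E,6R,8E,10E)-6-(tert-butyldimethylsilyloxy)-11-(4-methoxybenzyloxy)-3-methylundeca-2,8,10-trien-4-one, via (Z)-but-2-en-2-yllithium 13 (not isolated)
Conditions: 12, t-BuLi (2 equiv), Et2O, −78 °C; then 11, THF, −78 °C; aqueous work-up
Reagents that add atoms: none
Why: Bromine–lithium exchange is stereoretentive and the Weinreb ketone synthesis stops at the chelated tetrahedral adduct, delivering the (E)-2-methylbut-2-enoyl ketone with its two methyl groups cis on the alkene.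

Step 9
Reactants: 14 (2E,6R,8E,10E)-6-(tert-butyldimethylsilyloxy)-11-(4-methoxybenzyloxy)-3-methylundeca-2,8,10-trien-4-one
Product: 15 3α-(4-methoxybenzyloxy)-8β-(tert-butyldimethylsilyloxy)-10βH-11,12,13-trinoreremophil-1-en-6-one (cis-fused octalone)
Conditions: PhMe (0.01 M), BHT (10 mol %), base-washed sealed tube, 165 °C
Reagents that add atoms: none
Why: Concerted suprafacial thermal [4+2] cycloaddition, of the type known for 1,7,9-decatrien-3-ones that give cis-fused octalones, in which the C4=C5 alkene adds across C10=C1–C2=C3 and forms C5–C10 and C3–C4. Ring A closes as the new cyclohexene of the cycloaddition, and ring B closes in the same event as the six-membered ring made of the tether C6–C9 and the new C5–C10 bond. The (E)-dienophile geometry carries the two methyl groups into a cis C4/C5 relationship, the endo placement of the tether carbonyl under the diene puts H10 cis to the C5 methyl (cis fusion), and the (E)-enol ether terminus places O3 on the face opposite the C4 methyl. The step needs endo over exo and one diene face: endo is secured because the exo mode would push the C5 methyl over the diene, and the face is chosen by C8, whose silyloxy group lies equatorial on the chair-like tether whereas addition to the other face would make it axial and syn to C1. The tether-imposed regiochemistry opposes the polarisation of a 1-alkoxydiene, so the donor gives no rate help and heat is required, while dilution, BHT and base-washed glass protect the acid-labile dienol ether.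

Step 10
Reactants: 15 3α-(4-methoxybenzyloxy)-8β-(tert-butyldimethylsilyloxy)-10βH-11,12,13-trinoreremophil-1-en-6-one
Product: 16 3α-(4-methoxybenzyloxy)-8β-(tert-butyldimethylsilyloxy)-10βH-11,12,13-trinoreremophilan-6-one
Conditions: H2 (1 atm), Rh/Al2O3 (5 wt %), EtOAc, rt
Reagents that add atoms: none
Why: Heterogeneous hydrogenation of the only alkene, a cis-disubstituted cyclohexene, over rhodium on alumina, which does not hydrogenolyse allylic or benzylic C–O bonds.

Step 11
Reactants: 16 3α-(4-methoxybenzyloxy)-8β-(tert-butyldimethylsilyloxy)-10βH-11,12,13-trinoreremophilan-6-one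
Product: 18 3α-(4-methoxybenzyloxy)-8β-(tert-butyldimethylsilyloxy)-10βH-11,12,13-trinoreremophil-6-en-6-yl trifluoromethanesulfonate, via potassium enolate 17 (not isolated)
Conditions: KN(SiMe3)2, THF, −78 °C; then N-(5-chloro-2-pyridyl)bis(trifluoromethanesulfonimide), −78 °C
Reagents that add atoms: N-(5-chloro-2-pyridyl)bis(trifluoromethanesulfonimide), FC(F)(F)S(=O)(=O)N(c1ccc(Cl)cn1)S(=O)(=O)C(F)(F)F
Why: Enolisation can only go towards C7 because C5 is quaternary, and O-triflation with the Comins reagent at −78 °C outruns E1cB loss of the poor silyloxide leaving group.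

Step 12
Reactants: 18 3α-(4-methoxybenzyloxy)-8β-(tert-butyldimethylsilyloxy)-10βH-11,12,13-trinoreremophil-6-en-6-yl trifluoromethanesulfonate
Product: 19 3α-(4-methoxybenzyloxy)-8β-(tert-butyldimethylsilyloxy)-10βH-11,12,13-trinoreremophil-6-ene
Conditions: Pd(OAc)2 (5 mol %), PPh3 (10 mol %), HCO2H, Et3N, DMF, 60 °C
Reagents that add atoms: none
Why: Palladium-catalysed formate reduction of an enol triflate (oxidative addition to zerovalent palladium, formate decarboxylation, reductive elimination) replaces OTf by H and leaves the C6=C7 alkene and both ethers untouched.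

Step 13
Reactants: 19 3α-(4-methoxybenzyloxy)-8β-(tert-butyldimethylsilyloxy)-10βH-11,12,13-trinoreremophil-6-ene
Product: 20 3α-(4-methoxybenzyloxy)-10βH-11,12,13-trinoreremophil-6-en-8β-ol
Conditions: Bu4NF, THF, rt
Reagents that add atoms: none
Why: Fluoride-induced desilylation is free of selectivity issues because the TBS ether is the only silyl group present.

Step 14
Reactants: 20 3α-(4-methoxybenzyloxy)-10βH-11,12,13-trinoreremophil-6-en-8β-ol
Product: 21 3α-(4-methoxybenzyloxy)-10βH-11,12,13-trinoreremophil-6-en-8-one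
Conditions: Dess–Martin periodinane, CH2Cl2, rt
Reagents that add atoms: none
Why: Dess–Martin oxidation of the allylic alcohol erases the C8 control centre and completes a 1,3-carbonyl transposition to the C6=C7–C8=O enone.

Step 15
Reactants: 21 3α-(4-methoxybenzyloxy)-10βH-11,12,13-trinoreremophil-6-en-8-one; 22 1-(tert-butyldimethylsilyloxy)propan-2-one
Product: 25 3α-(4-methoxybenzyloxy)-10βH-furanoeremophilane (8,12-epoxyeremophila-7,11-diene), via lithium enolate 23 (not isolated), via aldol adduct 24 (not isolated)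
Conditions: LiBH(s-Bu)3, THF, −78 °C; then 22, −78 °C; then 2 M HCl, THF, rt
Reagents that add atoms: none
Why: Conjugate hydride addition gives the C7=C8 enolate regiospecifically (reductive aldol), its addition to the inductively activated α-silyloxy ketone forges C7–C11, and acid then removes the primary TBS group and drives hemiketalisation and double dehydration (Paal–Knorr-type cyclodehydration) to the aromatic furan, so the transient C7 and C11 centres do not matter.

Step 16
Reactants: 25 3α-(4-methoxybenzyloxy)-10βH-furanoeremophilane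
Product: 28 (7Z)-12-hydroxy-3α-(4-methoxybenzyloxy)-10βH-eremophil-7(11)-en-8-one, via furan endoperoxide 26 (not isolated), via (Z)-keto-enal 27 (not isolated)
Conditions: O2, hν, tetraphenylporphyrin (cat.), CH2Cl2, −78 °C; Me2S, −78 → −20 °C; then LiAlH(O-t-Bu)3, THF, −78 °C
Reagents that add atoms: dioxygen, O=O
Why: Furan photooxygenation ([4+2] addition of singlet oxygen), sulfide reduction of the endoperoxide to the cis-ene-dicarbonyl and chemoselective hydride reduction of the aldehyde beside the hindered ketone amount to a net hydration of the furan; because C8 and C12 were joined through the ring oxygen, C12 ends up cis to C8 and the (Z)-C7=C11 geometry is set, and running the sequence cold in one flask limits Z-to-E drift.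

Step 17
Reactants: 28 (7Z)-12-hydroxy-3α-(4-methoxybenzyloxy)-10βH-eremophil-7(11)-en-8-one
Product: 29 (7Z)-3α-(4-methoxybenzyloxy)-12-(triethylsilyloxy)-10βH-eremophil-7(11)-en-8-one
Conditions: TESCl, imidazole, CH2Cl2, 0 °C
Reagents that add atoms: triethylsilyl chloride, CC[Si](Cl)(CC)CC
Why: Silylation of the only free hydroxyl traps the open hydroxy-enone form and stops loss of water back to the furan.

Step 18
Reactants: 29 (7Z)-3α-(4-methoxybenzyloxy)-12-(triethylsilyloxy)-10βH-eremophil-7(11)-en-8-one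
Product: 32 (7Z)-3α-(4-methoxybenzyloxy)-9β,12-bis(triethylsilyloxy)-10βH-eremophil-7(11)-en-8-one, via sodium enolate 30 (not isolated), via 9β-hydroxy ketone 31 (not isolated)
Conditions: NaN(SiMe3)2, THF, −78 °C; 2-(phenylsulfonyl)-3-phenyloxaziridine, −78 °C; then TESCl, −78 → 0 °C
Reagents that add atoms: 2-(phenylsulfonyl)-3-phenyloxaziridine, O=S(=O)(c1ccccc1)N1OC1c1ccccc1; triethylsilyl chloride, CC[Si](Cl)(CC)CC
Why: Kinetic deprotonation of an enone takes place at the α′ position (C9), as for mesityl oxide or pulegone, and Davis oxaziridine hydroxylation of the cross-conjugated enolate should occur on the convex β face, anti to the axial C4–C5 bond, giving the equatorial 9β-alkoxide (also the thermodynamic epimer), which is silylated in the same flask.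

Step 19
Reactants: 32 (7Z)-3α-(4-methoxybenzyloxy)-9β,12-bis(triethylsilyloxy)-10βH-eremophil-7(11)-en-8-one
Product: 33 (7Z)-3α-hydroxy-9β,12-bis(triethylsilyloxy)-10βH-eremophil-7(11)-en-8-one
Conditions: DDQ, CH2Cl2–pH 7 buffer, 0 °C
Reagents that add atoms: none
Why: Oxidative PMB cleavage by DDQ (hydride abstraction, hydrolysis of the oxocarbenium ion) under buffered conditions frees only O3 and spares the TES ethers and the electron-poor enone.

Step 20
Reactants: 34 (E)-non-3-en-2-one; 35 triethyl phosphonoacetate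
Product: 36 ethyl (2E,4E)-3-methyldeca-2,4-dienoate
Conditions: 35, NaH, THF, 0 °C → reflux; chromatography
Reagents that add atoms: none
Why: Horner–Wadsworth–Emmons olefination of the methyl ketone gives mainly the (2E)-dienoate because the larger alkenyl group avoids the ester, and the minor (2Z) isomer is removed by chromatography.

Step 21
Reactants: 36 ethyl (2E,4E)-3-methyldeca-2,4-dienoate
Product: 37 (2E,4E)-3-methyldeca-2,4-dien-1-ol
Conditions: i-Bu2AlH, CH2Cl2, −78 °C
Reagents that add atoms: none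
Why: 1,2-Reduction of the conjugated ester to the allylic alcohol leaves the diene and its geometry untouched.

Step 22
Reactants: 37 (2E,4E)-3-methyldeca-2,4-dien-1-ol
Product: 38 (2E,4E)-3-methyldeca-2,4-dienal
Conditions: MnO2, CH2Cl2, rt
Reagents that add atoms: none
Why: Mild heterogeneous oxidation of a dienylic alcohol preserves both alkene geometries.

Step 23
Reactants: 38 (2E,4E)-3-methyldeca-2,4-dienal; 35 triethyl phosphonoacetate
Product: 39 ethyl (2E,4E,6E)-5-methyldodeca-2,4,6-trienoate
Conditions: 35, NaH, THF, 0 °C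
Reagents that add atoms: none
Why: Horner–Wadsworth–Emmons olefination of an aldehyde with a stabilised phosphonate anion is highly (E)-selective.

Step 24
Reactants: 39 ethyl (2E,4E,6E)-5-methyldodeca-2,4,6-trienoate
Product: 40 (2E,4E,6E)-5-methyldodeca-2,4,6-trienoic acid
Conditions: LiOH, THF–H2O, rt; then 1 M HCl
Reagents that add atoms: lithium hydroxide, [Li+].[OH-]
Why: Saponification of the unhindered ethyl ester, the fully conjugated trienoate having no tendency to deconjugate under these conditions.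

Step 25
Reactants: 33 (7Z)-3α-hydroxy-9β,12-bis(triethylsilyloxy)-10βH-eremophil-7(11)-en-8-one; 40 (2E,4E,6E)-5-methyldodeca-2,4,6-trienoic acid
Product: 42 (7Z)-8-oxo-9β,12-bis(triethylsilyloxy)-10βH-eremophil-7(11)-en-3α-yl (2E,4E,6E)-5-methyldodeca-2,4,6-trienoate, via mixed anhydride 41 (not isolated)
Conditions: 40, 2,4,6-trichlorobenzoyl chloride, Et3N, PhMe, rt; then 33, DMAP, rt
Reagents that add atoms: none
Why: Yamaguchi esterification, in which DMAP attacks the mixed anhydride at the less hindered trienoyl carbonyl and the acylpyridinium ion acylates the only free hydroxyl (equatorial O3) with retention at C3.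

Step 26
Reactants: 42 (7Z)-8-oxo-9β,12-bis(triethylsilyloxy)-10βH-eremophil-7(11)-en-3α-yl (2E,4E,6E)-5-methyldodeca-2,4,6-trienoate
Product: 43 (3R,4R,5R,9R,10S,7Z)-9β,12-dihydroxy-8-oxo-10βH-eremophil-7(11)-en-3α-yl (2E,4E,6E)-5-methyldodeca-2,4,6-trienoate (CNP0226738.1)
Conditions: HF·pyridine, pyridine, THF, 0 °C
Reagents that add atoms: none
Why: Buffered fluoride cleavage of both labile TES ethers, the excess pyridine keeping the medium too weakly acidic for dehydration of the (Z)-γ-hydroxy enone to the furan, for α-ketol shift or for ester cleavage.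

**Compound list**

1 | ethyl (S)-4-chloro-3-hydroxybutanoate | CCOC(=O)C[C@H](O)CCl | starting material
2 | ethyl 2-[(2S)-oxiran-2-yl]acetate | CCOC(=O)C[C@H]1CO1 | intermediate
3 | vinylmagnesium bromide | C=C[Mg]Br | starting material
4 | ethyl (R)-3-hydroxyhex-5-enoate | CCOC(=O)C[C@H](O)CC=C | intermediate
5 | (3R)-3-hydroxy-N-methoxy-N-methylhex-5-enamide | CON(C)C(=O)C[C@H](O)CC=C | intermediate
6 | (3R)-3-(tert-butyldimethylsilyloxy)-N-methoxy-N-methylhex-5-enamide | CON(C)C(=O)C[C@H](O[Si](C)(C)C(C)(C)C)CC=C | intermediate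
7 | (E)-crotonaldehyde | C/C=C/C=O | starting material
8 | (3R,5E)-3-(tert-butyldimethylsilyloxy)-N-methoxy-N-methyl-7-oxohept-5-enamide | CON(C)C(=O)C[C@H](O[Si](C)(C)C(C)(C)C)C/C=C/C=O | intermediate
9 | (3R,5E,7E)-3-(tert-butyldimethylsilyloxy)-8-iodo-N-methoxy-N-methylocta-5,7-dienamide | CON(C)C(=O)C[C@H](O[Si](C)(C)C(C)(C)C)C/C=C/C=C/I | intermediate
10 | 4-methoxybenzyl alcohol | COc1ccc(CO)cc1 | starting material
11 | (3R,5E,7E)-3-(tert-butyldimethylsilyloxy)-N-methoxy-8-(4-methoxybenzyloxy)-N-methylocta-5,7-dienamide | CON(C)C(=O)C[C@H](O[Si](C)(C)C(C)(C)C)C/C=C/C=C/OCc1ccc(OC)cc1 | intermediate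
12 | (E)-2-bromobut-2-ene | C/C=C(\C)Br | starting material
13 | (Z)-but-2-en-2-yllithium (methyl groups cis) | C/C=C(\C)[Li] | intermediate
14 | (2E,6R,8E,10E)-6-(tert-butyldimethylsilyloxy)-11-(4-methoxybenzyloxy)-3-methylundeca-2,8,10-trien-4-one | C/C=C(\C)C(=O)C[C@H](O[Si](C)(C)C(C)(C)C)C/C=C/C=C/OCc1ccc(OC)cc1 | intermediate
15 | 3α-(4-methoxybenzyloxy)-8β-(tert-butyldimethylsilyloxy)-10βH-11,12,13-trinoreremophil-1-en-6-one | COc1ccc(CO[C@@H]2C=C[C@@H]3C[C@@H](O[Si](C)(C)C(C)(C)C)CC(=O)[C@]3(C)[C@H]2C)cc1 | intermediate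
16 | 3α-(4-methoxybenzyloxy)-8β-(tert-butyldimethylsilyloxy)-10βH-11,12,13-trinoreremophilan-6-one | COc1ccc(CO[C@@H]2CC[C@@H]3C[C@@H](O[Si](C)(C)C(C)(C)C)CC(=O)[C@]3(C)[C@H]2C)cc1 | intermediate
17 | potassium C6=C7 enolate of 16 | COc1ccc(CO[C@@H]2CC[C@@H]3C[C@@H](O[Si](C)(C)C(C)(C)C)C=C([O-])[C@]3(C)[C@H]2C)cc1.[K+] | intermediate
18 | C6 enol triflate of 16 | COc1ccc(CO[C@@H]2CC[C@@H]3C[C@@H](O[Si](C)(C)C(C)(C)C)C=C(OS(=O)(=O)C(F)(F)F)[C@]3(C)[C@H]2C)cc1 | intermediate
19 | 3α-(4-methoxybenzyloxy)-8β-(tert-butyldimethylsilyloxy)-10βH-11,12,13-trinoreremophil-6-ene | COc1ccc(CO[C@@H]2CC[C@@H]3C[C@@H](O[Si](C)(C)C(C)(C)C)C=C[C@]3(C)[C@H]2C)cc1 | intermediate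
20 | 3α-(4-methoxybenzyloxy)-10βH-11,12,13-trinoreremophil-6-en-8β-ol | COc1ccc(CO[C@@H]2CC[C@@H]3C[C@@H](O)C=C[C@]3(C)[C@H]2C)cc1 | intermediate
21 | 3α-(4-methoxybenzyloxy)-10βH-11,12,13-trinoreremophil-6-en-8-one | COc1ccc(CO[C@@H]2CC[C@@H]3CC(=O)C=C[C@]3(C)[C@H]2C)cc1 | intermediate
22 | 1-(tert-butyldimethylsilyloxy)propan-2-one | CC(=O)CO[Si](C)(C)C(C)(C)C | starting material
23 | lithium C7=C8 enolate from 21 | COc1ccc(CO[C@@H]2CC[C@@H]3CC([O-])=CC[C@]3(C)[C@H]2C)cc1.[Li+] | intermediate
24 | C7 aldol adduct (mixture at C7 and C11) | COc1ccc(CO[C@@H]2CC[C@@H]3CC(=O)C(C[C@]3(C)[C@H]2C)C(C)(O)CO[Si](C)(C)C(C)(C)C)cc1 | intermediate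
25 | 3α-(4-methoxybenzyloxy)-10βH-furanoeremophilane | COc1ccc(CO[C@@H]2CC[C@@H]3Cc4occ(C)c4C[C@]3(C)[C@H]2C)cc1 | intermediate
26 | 8,12-endoperoxide of furan 25 | COc1ccc(CO[C@@H]2CC[C@@H]3CC45OOC(O4)C(C)=C5C[C@]3(C)[C@H]2C)cc1 | intermediate
27 | (7Z)-3α-(4-methoxybenzyloxy)-8-oxo-10βH-eremophil-7(11)-en-12-al | COc1ccc(CO[C@@H]2CC[C@@H]3CC(=O)/C(=C(/C)C=O)C[C@]3(C)[C@H]2C)cc1 | intermediate
28 | (7Z)-12-hydroxy-3α-(4-methoxybenzyloxy)-10βH-eremophil-7(11)-en-8-one | COc1ccc(CO[C@@H]2CC[C@@H]3CC(=O)/C(=C(/C)CO)C[C@]3(C)[C@H]2C)cc1 | intermediate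
29 | (7Z)-3α-(4-methoxybenzyloxy)-12-(triethylsilyloxy)-10βH-eremophil-7(11)-en-8-one | COc1ccc(CO[C@@H]2CC[C@@H]3CC(=O)/C(=C(/C)CO[Si](CC)(CC)CC)C[C@]3(C)[C@H]2C)cc1 | intermediate
30 | sodium C8=C9 enolate of 29 | COc1ccc(CO[C@@H]2CC[C@@H]3C=C([O-])/C(=C(/C)CO[Si](CC)(CC)CC)C[C@]3(C)[C@H]2C)cc1.[Na+] | intermediate
31 | (7Z)-9β-hydroxy-3α-(4-methoxybenzyloxy)-12-(triethylsilyloxy)-10βH-eremophil-7(11)-en-8-one | COc1ccc(CO[C@@H]2CC[C@@H]3[C@@H](O)C(=O)/C(=C(/C)CO[Si](CC)(CC)CC)C[C@]3(C)[C@H]2C)cc1 | intermediate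
32 | (7Z)-3α-(4-methoxybenzyloxy)-9β,12-bis(triethylsilyloxy)-10βH-eremophil-7(11)-en-8-one | COc1ccc(CO[C@@H]2CC[C@@H]3[C@@H](O[Si](CC)(CC)CC)C(=O)/C(=C(/C)CO[Si](CC)(CC)CC)C[C@]3(C)[C@H]2C)cc1 | intermediate
33 | (7Z)-3α-hydroxy-9β,12-bis(triethylsilyloxy)-10βH-eremophil-7(11)-en-8-one | O[C@@H]1CC[C@@H]2[C@@H](O[Si](CC)(CC)CC)C(=O)/C(=C(/C)CO[Si](CC)(CC)CC)C[C@]2(C)[C@H]1C | intermediate
34 | (E)-non-3-en-2-one | CCCCC/C=C/C(C)=O | starting material
35 | triethyl phosphonoacetate | CCOC(=O)CP(=O)(OCC)OCC | starting material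
36 | ethyl (2E,4E)-3-methyldeca-2,4-dienoate | CCCCC/C=C/C(C)=C/C(=O)OCC | intermediate
37 | (2E,4E)-3-methyldeca-2,4-dien-1-ol | CCCCC/C=C/C(C)=C/CO | intermediate
38 | (2E,4E)-3-methyldeca-2,4-dienal | CCCCC/C=C/C(C)=C/C=O | intermediate
39 | ethyl (2E,4E,6E)-5-methyldodeca-2,4,6-trienoate | CCCCC/C=C/C(C)=C/C=C/C(=O)OCC | intermediate
40 | (2E,4E,6E)-5-methyldodeca-2,4,6-trienoic acid | CCCCC/C=C/C(C)=C/C=C/C(=O)O | intermediate
41 | (2E,4E,6E)-5-methyldodeca-2,4,6-trienoic 2,4,6-trichlorobenzoic anhydride | CCCCC/C=C/C(C)=C/C=C/C(=O)OC(=O)c1c(Cl)cc(Cl)cc1Cl | intermediate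
42 | (7Z)-8-oxo-9β,12-bis(triethylsilyloxy)-10βH-eremophil-7(11)-en-3α-yl (2E,4E,6E)-5-methyldodeca-2,4,6-trienoate | CCCCC/C=C/C(C)=C/C=C/C(=O)O[C@@H]1CC[C@@H]2[C@@H](O[Si](CC)(CC)CC)C(=O)/C(=C(/C)CO[Si](CC)(CC)CC)C[C@]2(C)[C@H]1C | intermediate
43 | CNP0226738.1, (3R,4R,5R,9R,10S,7Z)-9β,12-dihydroxy-8-oxo-10βH-eremophil-7(11)-en-3α-yl (2E,4E,6E)-5-methyldodeca-2,4,6-trienoate | CCCCC/C=C/C(C)=C/C=C/C(=O)O[C@@H]1CC[C@@H]2[C@@H](O)C(=O)/C(=C(/C)CO)C[C@]2(C)[C@H]1C | target

**Totals**

- Total step count: 26.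
- Longest linear sequence: 21 steps (steps 1–19, 25 and 26).
- The side chain (steps 20–24) is made in parallel.

**The three steps most likely to fail**

**Step 9.**
- What may go wrong: the cycloaddition may be too slow, because a trisubstituted dienophile has to form a quaternary centre against the polarisation of the alkoxydiene. Prolonged heating would then cause thermal decay of the dienol ether, or erosion of the endo and facial preference.
- Fallback: the same two bonds are formed, but O3 is masked as boron. The diene is then no longer polarised against the tether and tolerates an aluminium Lewis acid on the ketone. The fallback sets out from 6 and comes back at 15.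
- Addition of 13 to 6 gives (2E,6R)-6-(tert-butyldimethylsilyloxy)-3-methylnona-2,8-dien-4-one F1.
- Cross-metathesis with 7 gives (2E,5R,8E)-5-(tert-butyldimethylsilyloxy)-8-methyl-7-oxodeca-2,8-dienal F2.
- Takai–Utimoto olefination with Cl2CHB(pin), CrCl2 and LiI gives the (E,E)-dienylboronate (2E,6R,8E,10E)-6-(tert-butyldimethylsilyloxy)-3-methyl-11-(4,4,5,5-tetramethyl-1,3,2-dioxaborolan-2-yl)undeca-2,8,10-trien-4-one F3.
- EtAlCl2 in CH2Cl2 at low temperature promotes the intramolecular Diels–Alder reaction to the allylboronate 3α-(pinacolatoboryl)-8β-(tert-butyldimethylsilyloxy)-10βH-11,12,13-trinoreremophil-1-en-6-one F4.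
- NaBO3·4H2O oxidises the C–B bond with retention to 3α-hydroxy-8β-(tert-butyldimethylsilyloxy)-10βH-11,12,13-trinoreremophil-1-en-6-one F5.
- 4-Methoxybenzyl trichloroacetimidate with catalytic La(OTf)3 then gives 15.

**Step 15.**
- What may go wrong: hydride delivery to C6 beside the quaternary C5 may be slow, so that 1,2-reduction competes. Addition of the enolate to a ketone is also reversible, so that retro-aldol and proton transfer may simply return the saturated ketone.
- Fallback: the reversible aldol is replaced by an irreversible Michael addition, and a different hydride source is used. The fallback sets out from 21 and comes back at 25.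
- RhCl(PPh3)3-catalysed 1,4-hydrosilylation with Et3SiH gives the triethylsilyl enol ether 3α-(4-methoxybenzyloxy)-8-(triethylsilyloxy)-10βH-11,12,13-trinoreremophil-7-ene F6.
- SnCl4-mediated Mukaiyama–Michael addition to (E)-1-nitropropene at −78 °C with hydrolytic Nef work-up gives the γ-keto aldehyde 3α-(4-methoxybenzyloxy)-8-oxo-10βH-eremophilan-12-al F7.
- Catalytic p-TsOH closes F7 to furan 25 (Paal–Knorr).

**Step 16.**
- What may go wrong: Z-to-E isomerisation of the ene-dicarbonyl stage, over-reduction at the ketone, or loss of water from the hydroxy enone back to the furan.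
- Fallback: C8 and C12 are kept inside a lactone ring until C12 is protected. The fallback sets out from 25 and comes back at 29.
- Photooxygenation in the presence of i-Pr2NEt fragments the endoperoxide by loss of H12 to the γ-hydroxybutenolide 8-hydroxy-3α-(4-methoxybenzyloxy)-10βH-eremophil-7(11)-en-12,8-olide F8.
- NaBH4 reduces F8, through its open keto-acid form, to the butenolide 3α-(4-methoxybenzyloxy)-10βH-eremophil-7(11)-en-12,8-olide F9.
- Excess i-Bu2AlH gives the diol (7Z)-3α-(4-methoxybenzyloxy)-10βH-eremophil-7(11)-ene-8,12-diol F10.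
- One equivalent of TESCl with imidazole at −20 °C silylates the primary hydroxyl to (7Z)-3α-(4-methoxybenzyloxy)-12-(triethylsilyloxy)-10βH-eremophil-7(11)-en-8-ol F11.
- MnO2 oxidises the allylic C8 alcohol of F11 to 29.

**Further compounds**

F1 | step 9 | (2E,6R)-6-(tert-butyldimethylsilyloxy)-3-methylnona-2,8-dien-4-one | C/C=C(\C)C(=O)C[C@H](O[Si](C)(C)C(C)(C)C)CC=C
F2 | step 9 | (2E,5R,8E)-5-(tert-butyldimethylsilyloxy)-8-methyl-7-oxodeca-2,8-dienal | C/C=C(\C)C(=O)C[C@H](O[Si](C)(C)C(C)(C)C)C/C=C/C=O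
F3 | step 9 | (2E,6R,8E,10E)-6-(tert-butyldimethylsilyloxy)-3-methyl-11-(4,4,5,5-tetramethyl-1,3,2-dioxaborolan-2-yl)undeca-2,8,10-trien-4-one | C/C=C(\C)C(=O)C[C@H](O[Si](C)(C)C(C)(C)C)C/C=C/C=C/B1OC(C)(C)C(C)(C)O1
F4 | step 9 | 3α-(pinacolatoboryl)-8β-(tert-butyldimethylsilyloxy)-10βH-11,12,13-trinoreremophil-1-en-6-one | CC1(C)OB(OC1(C)C)[C@@H]2C=C[C@@H]3C[C@@H](O[Si](C)(C)C(C)(C)C)CC(=O)[C@]3(C)[C@H]2C
F5 | step 9 | 3α-hydroxy-8β-(tert-butyldimethylsilyloxy)-10βH-11,12,13-trinoreremophil-1-en-6-one | O[C@@H]1C=C[C@@H]2C[C@@H](O[Si](C)(C)C(C)(C)C)CC(=O)[C@]2(C)[C@H]1C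
F6 | step 15 | 3α-(4-methoxybenzyloxy)-8-(triethylsilyloxy)-10βH-11,12,13-trinoreremophil-7-ene | COc1ccc(CO[C@@H]2CC[C@@H]3CC(O[Si](CC)(CC)CC)=CC[C@]3(C)[C@H]2C)cc1
F7 | step 15 | 3α-(4-methoxybenzyloxy)-8-oxo-10βH-eremophilan-12-al (mixture at C7 and C11) | COc1ccc(CO[C@@H]2CC[C@@H]3CC(=O)C(C[C@]3(C)[C@H]2C)C(C)C=O)cc1
F8 | step 16 | 8-hydroxy-3α-(4-methoxybenzyloxy)-10βH-eremophil-7(11)-en-12,8-olide (mixture at C8) | COc1ccc(CO[C@@H]2CC[C@@H]3CC4(O)OC(=O)C(C)=C4C[C@]3(C)[C@H]2C)cc1
F9 | step 16 | 3α-(4-methoxybenzyloxy)-10βH-eremophil-7(11)-en-12,8-olide (mixture at C8) | COc1ccc(CO[C@@H]2CC[C@@H]3CC4OC(=O)C(C)=C4C[C@]3(C)[C@H]2C)cc1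
F10 | step 16 | (7Z)-3α-(4-methoxybenzyloxy)-10βH-eremophil-7(11)-ene-8,12-diol (mixture at C8) | COc1ccc(CO[C@@H]2CC[C@@H]3CC(O)/C(=C(/C)CO)C[C@]3(C)[C@H]2C)cc1
F11 | step 16 | (7Z)-3α-(4-methoxybenzyloxy)-12-(triethylsilyloxy)-10βH-eremophil-7(11)-en-8-ol (mixture at C8) | COc1ccc(CO[C@@H]2CC[C@@H]3CC(O)/C(=C(/C)CO[Si](CC)(CC)CC)C[C@]3(C)[C@H]2C)cc1
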